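**Retrosynthetic overview**

1. Ring positions are numbered O1, C2 (carries the pentenynyl chain), C3 (Cl), C4 (CH2), C5 (Br), C6 (carries the bromopentenyl chain). The (Z)-enyne is traced back to a C2–CH2–CHO aldehyde (Peterson olefination), and the axial Cl at C3 and axial Br at C5 to equatorial hydroxyl groups (two SN2 inversions).
2. Key disconnection: the resulting 3-hydroxy-5-oxo-oxane-2-acetate is cut at C3–C4 (aldol) and O1–C2 (oxa-Michael). This gives an (R)-α-hydroxy methyl ketone (C4, C5, C6, O1 and the finished (E)-bromopentenyl chain) and a four-carbon (E)-4-oxo-enoate (C3, C2 and two side-chain carbons).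
3. Enabling feature: once the halogens are traced back to oxygen, C3(OH)–C4H2–C5(=O) is a β-hydroxy ketone with an unsubstituted C4, and O1 lies β to the first side-chain carbon beyond C2 (an ester carbonyl in the precursor). The all-cis target corresponds to an all-equatorial, 2,6-cis oxygenated oxane.
4. The hydroxy ketone comes from an auxiliary-controlled glycolate alkylation with an (E)-2-bromoallylic bromide, itself made from a pentynoate by syn-stannylcupration and bromodestannylation.
5. Ring formation: the oxane is the only ring and is closed in step 10.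

Key step: step 10

Remark: every starting material of the route and every reagent named in it is assumed to be commercially available; the oxane positions are numbered as in the first line of the overview.

**Route**

Step 1
Reactants: 1 ethyl pent-2-ynoate
Product: 2 ethyl (2E)-3-(tributylstannyl)pent-2-enoate
Conditions: Bu3SnH, LiN(i-Pr)2, THF, 0 °C; CuBr·SMe2, −78 °C; then 1, MeOH, −78 °C
Reagents that add atoms: tributyltin hydride, CCCC[SnH](CCCC)CCCC
Why: Stannylcupration should add tin and copper syn across the ynoate with tin at C3, and protonation of the vinylcopper by MeOH at −78 °C before it isomerizes should leave tin trans to the ester, which fixes the later (E)-bromoalkene.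

Step 2
Reactants: 2 ethyl (2E)-3-(tributylstannyl)pent-2-enoate
Product: 3 ethyl (2E)-3-bromopent-2-enoate
Conditions: Br2, CH2Cl2, −78 °C
Reagents that add atoms: bromine, BrBr
Why: Bromodestannylation is an ipso electrophilic substitution that should replace tin by bromine with retention of the alkene geometry.

Step 3
Reactants: 3 ethyl (2E)-3-bromopent-2-enoate
Product: 4 (2E)-3-bromopent-2-en-1-ol
Conditions: i-Bu2AlH, CH2Cl2, −78 → 0 °C
Reagents that add atoms: none
Why: Hydride reduction of the ester with i-Bu2AlH should give the allylic alcohol without touching the vinyl bromide.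

Step 4
Reactants: 4 (2E)-3-bromopent-2-en-1-ol
Product: 5 (2E)-1,3-dibromopent-2-ene
Conditions: CBr4, PPh3, CH2Cl2, 0 °C
Reagents that add atoms: carbon tetrabromide, BrC(Br)(Br)Br
Why: The Appel reaction should convert the primary allylic alcohol into the bromide under neutral conditions without allylic transposition or loss of geometry.

Step 5
Reactants: 6 (4S)-4-benzyl-1,3-oxazolidin-2-one; 7 (benzyloxy)acetyl chloride
Product: 8 (4S)-4-benzyl-3-[(benzyloxy)acetyl]-1,3-oxazolidin-2-one
Conditions: n-BuLi, THF, −78 °C; then 7, −78 → 0 °C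
Reagents that add atoms: none
Why: N-Acylation of the lithiated oxazolidinone with an acid chloride is the standard way to attach an Evans auxiliary.

Step 6
Reactants: 8 (4S)-4-benzyl-3-[(benzyloxy)acetyl]-1,3-oxazolidin-2-one; 5 (2E)-1,3-dibromopent-2-ene
Product: 9 (4S)-4-benzyl-3-[(2R,4E)-2-(benzyloxy)-5-bromohept-4-enoyl]-1,3-oxazolidin-2-one
Conditions: NaN(SiMe3)2, THF, −78 °C; then 5, −78 → −45 °C
Reagents that add atoms: none
Why: In this Evans auxiliary alkylation the chelated sodium (Z)-enolate of the glycolyl imide should be alkylated by the allylic bromide on the face opposite the benzyl group, which sets the (2R) center that becomes C6.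

Step 7
Reactants: 9 (4S)-4-benzyl-3-[(2R,4E)-2-(benzyloxy)-5-bromohept-4-enoyl]-1,3-oxazolidin-2-one
Product: 10 (2R,4E)-2-(benzyloxy)-5-bromo-N-methoxy-N-methylhept-4-enamide
Conditions: MeNH(OMe)·HCl, AlMe3, CH2Cl2, −10 → 0 °C
Reagents that add atoms: N,O-dimethylhydroxylamine hydrochloride, CNOC.Cl
Why: Aluminium amide transamination (Weinreb amide formation) should cleave the auxiliary at the exocyclic carbonyl without epimerizing the α-alkoxy center.

Step 8
Reactants: 10 (2R,4E)-2-(benzyloxy)-5-bromo-N-methoxy-N-methylhept-4-enamide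
Product: 11 (3R,5E)-3-(benzyloxy)-6-bromooct-5-en-2-one
Conditions: MeMgBr, THF, −10 °C
Reagents that add atoms: methylmagnesium bromide, C[Mg]Br
Why: In the Weinreb ketone synthesis the chelated tetrahedral intermediate should stop at mono-addition and release the methyl ketone on work-up.

Step 9
Reactants: 11 (3R,5E)-3-(benzyloxy)-6-bromooct-5-en-2-one
Product: 12 (3R,5E)-6-bromo-3-hydroxyoct-5-en-2-one
Conditions: BCl3, CH2Cl2, −78 °C; then MeOH
Reagents that add atoms: none
Why: Lewis acid debenzylation with BCl3, assisted by chelation to the neighbouring ketone, should free the hydroxyl group at −78 °C while the vinyl bromide, which rules out hydrogenolysis, stays intact.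

Step 10
Reactants: 12 (3R,5E)-6-bromo-3-hydroxyoct-5-en-2-one; 13 ethyl (2E)-4-oxobut-2-enoate
Product: 15 ethyl 2-[(2S,3R,6R)-6-[(2E)-3-bromopent-2-en-1-yl]-3-hydroxy-5-oxooxan-2-yl]acetate, via open-chain aldol adduct 14 (not isolated)
Conditions: TiCl4, i-Pr2NEt, CH2Cl2, −78 °C; then 13, −78 °C; then EtOH, DBU, −78 → 0 °C
Reagents that add atoms: none
Why: Proposed new method: TiCl4 with i-Pr2NEt should turn 12 into a five-membered titanium alkoxide–enolate chelate (O1–Ti–O–C5, enolized at the C4 methyl group), the titanium-bound aldehyde of 13 should then add through a chair-like Zimmerman–Traxler array on the chelate face away from the C6 side chain to form C4–C3 in the 1,4-anti sense (3R, adduct 14), and ethanol with DBU should release O1–H for a reversible oxa-Michael addition to the γ-hydroxy enoate that forms O1–C2; the closest known reaction types are the titanium-mediated 1,4-anti aldol reaction of α-benzyloxy methyl ketones and the base-mediated oxa-Michael closure of ζ-hydroxy enoates to 2,6-cis oxanes. The oxane closes in the 6-exo-trig mode. C3 is controlled by the C6 stereocenter through the titanium chelate, and C2 by the chair-like, equilibrating closure that places the CH2CO2Et group equatorial, cis to the C6 side chain and trans to the C3 hydroxyl. The step needs enolization at C4 and not at C6–H, 1,2-addition to the aldehyde and not conjugate addition, and ring closure before retro-aldol or dehydration; the hindered amine at −78 °C, the far more electrophilic enal carbonyl, and the mild base at or below 0 °C acting on an enoate activated by its γ-oxygen are meant to secure these.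

Step 11
Reactants: 15 ethyl 2-[(2S,3R,6R)-6-[(2E)-3-bromopent-2-en-1-yl]-3-hydroxy-5-oxooxan-2-yl]acetate
Product: 16 ethyl 2-[(2S,3R,6R)-6-[(2E)-3-bromopent-2-en-1-yl]-3-[(tert-butyldimethylsilyl)oxy]-5-oxooxan-2-yl]acetate
Conditions: TBSOTf, 2,6-lutidine, CH2Cl2, −78 °C
Reagents that add atoms: tert-butyldimethylsilyl trifluoromethanesulfonate, CC(C)(C)[Si](C)(C)OS(=O)(=O)C(F)(F)F
Why: Silylation of the equatorial C3 hydroxyl at −78 °C should differentiate it from the C5 oxygen and block retro-aldol or dehydration of the β-hydroxy ketone.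

Step 12
Reactants: 16 ethyl 2-[(2S,3R,6R)-6-[(2E)-3-bromopent-2-en-1-yl]-3-[(tert-butyldimethylsilyl)oxy]-5-oxooxan-2-yl]acetate
Product: 17 ethyl 2-[(2S,3R,5S,6R)-6-[(2E)-3-bromopent-2-en-1-yl]-3-[(tert-butyldimethylsilyl)oxy]-5-hydroxyoxan-2-yl]acetate
Conditions: NaBH4, MeOH, −78 → −40 °C
Reagents that add atoms: none
Why: In this borohydride reduction the small hydride should attack C5 axially, past only the axial hydrogen at C3, to give the equatorial (5S) alcohol trans to the C6 side chain.

Step 13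
Reactants: 17 ethyl 2-[(2S,3R,5S,6R)-6-[(2E)-3-bromopent-2-en-1-yl]-3-[(tert-butyldimethylsilyl)oxy]-5-hydroxyoxan-2-yl]acetate
Product: 18 ethyl 2-[(2S,3R,5R,6R)-5-bromo-6-[(2E)-3-bromopent-2-en-1-yl]-3-[(tert-butyldimethylsilyl)oxy]oxan-2-yl]acetate
Conditions: CBr4, (n-C8H17)3P, toluene, 70 °C
Reagents that add atoms: carbon tetrabromide, BrC(Br)(Br)Br
Why: Appel bromination with trioctylphosphine in a non-polar solvent should displace the oxyphosphonium group by SN2 inversion and give the axial (5R) bromide cis to the C6 side chain.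

Step 14
Reactants: 18 ethyl 2-[(2S,3R,5R,6R)-5-bromo-6-[(2E)-3-bromopent-2-en-1-yl]-3-[(tert-butyldimethylsilyl)oxy]oxan-2-yl]acetate
Product: 19 2-[(2S,3R,5R,6R)-5-bromo-6-[(2E)-3-bromopent-2-en-1-yl]-3-[(tert-butyldimethylsilyl)oxy]oxan-2-yl]acetaldehyde
Conditions: i-Bu2AlH, CH2Cl2, −78 °C
Reagents that add atoms: none
Why: Partial reduction of the ester with i-Bu2AlH at −78 °C should stop at the aluminium hemiacetal, stabilized by the β ring oxygen, and release the aldehyde on work-up.

Step 15
Reactants: 19 2-[(2S,3R,5R,6R)-5-bromo-6-[(2E)-3-bromopent-2-en-1-yl]-3-[(tert-butyldimethylsilyl)oxy]oxan-2-yl]acetaldehyde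
Product: 20 tert-butyl({(2S,3R,5R,6R)-5-bromo-6-[(2E)-3-bromopent-2-en-1-yl]-2-[(2Z)-5-(triisopropylsilyl)pent-2-en-4-yn-1-yl]oxan-3-yl}oxy)dimethylsilane
Conditions: 1,3-bis(triisopropylsilyl)propyne, n-BuLi, THF, −78 °C; then 19, −78 → −20 °C
Reagents that add atoms: 1,3-bis(triisopropylsilyl)propyne, CC(C)[Si](CC#C[Si](C(C)C)(C(C)C)C(C)C)(C(C)C)C(C)C
Why: Peterson olefination with the lithiated bis-silylpropyne should give the (Z)-enyne through syn elimination of the kinetically formed β-silyl alkoxide.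

Step 16
Reactants: 20 tert-butyl({(2S,3R,5R,6R)-5-bromo-6-[(2E)-3-bromopent-2-en-1-yl]-2-[(2Z)-5-(triisopropylsilyl)pent-2-en-4-yn-1-yl]oxan-3-yl}oxy)dimethylsilane
Product: 21 (2S,3R,5R,6R)-5-bromo-6-[(2E)-3-bromopent-2-en-1-yl]-2-[(2Z)-pent-2-en-4-yn-1-yl]oxan-3-ol
Conditions: Bu4NF, THF, 0 °C → rt
Reagents that add atoms: none
Why: Fluoride-mediated desilylation should remove the alkynyl silyl group and the secondary silyl ether in one step.

Step 17
Reactants: 21 (2S,3R,5R,6R)-5-bromo-6-[(2E)-3-bromopent-2-en-1-yl]-2-[(2Z)-pent-2-en-4-yn-1-yl]oxan-3-ol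
Product: 22 (2S,3S,5R,6R)-5-bromo-6-[(2E)-3-bromopent-2-en-1-yl]-3-chloro-2-[(2Z)-pent-2-en-4-yn-1-yl]oxane
Conditions: CCl4, (n-C8H17)3P, toluene, 80 °C
Reagents that add atoms: carbon tetrachloride, ClC(Cl)(Cl)Cl
Why: Appel chlorination with trioctylphosphine should convert the equatorial C3 alcohol by SN2 inversion into the axial (3S) chloride, cis to the C2 side chain as in the target.

**Compound list**

1 | ethyl pent-2-ynoate | CCC#CC(=O)OCC | starting material
2 | ethyl (2E)-3-(tributylstannyl)pent-2-enoate | CCOC(=O)/C=C(/[Sn](CCCC)(CCCC)CCCC)CC | intermediate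
3 | ethyl (2E)-3-bromopent-2-enoate | CCOC(=O)/C=C(/Br)CC | intermediate
4 | (2E)-3-bromopent-2-en-1-ol | OC/C=C(/Br)CC | intermediate
5 | (2E)-1,3-dibromopent-2-ene | BrC/C=C(/Br)CC | intermediate
6 | (4S)-4-benzyl-1,3-oxazolidin-2-one | O=C1N[C@@H](Cc2ccccc2)CO1 | starting material
7 | (benzyloxy)acetyl chloride | O=C(Cl)COCc1ccccc1 | starting material
8 | (4S)-4-benzyl-3-[(benzyloxy)acetyl]-1,3-oxazolidin-2-one | O=C1OC[C@H](Cc2ccccc2)N1C(=O)COCc3ccccc3 | intermediate
9 | (4S)-4-benzyl-3-[(2R,4E)-2-(benzyloxy)-5-bromohept-4-enoyl]-1,3-oxazolidin-2-one | O=C1OC[C@H](Cc2ccccc2)N1C(=O)[C@H](OCc3ccccc3)C/C=C(/Br)CC | intermediate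
10 | (2R,4E)-2-(benzyloxy)-5-bromo-N-methoxy-N-methylhept-4-enamide | CON(C)C(=O)[C@H](OCc1ccccc1)C/C=C(/Br)CC | intermediate
11 | (3R,5E)-3-(benzyloxy)-6-bromooct-5-en-2-one | CC(=O)[C@H](OCc1ccccc1)C/C=C(/Br)CC | intermediate
12 | (3R,5E)-6-bromo-3-hydroxyoct-5-en-2-one | CC(=O)[C@H](O)C/C=C(/Br)CC | intermediate
13 | ethyl (2E)-4-oxobut-2-enoate | CCOC(=O)/C=C/C=O | starting material
14 | ethyl (2E,4R,7R,9E)-10-bromo-4,7-dihydroxy-6-oxododeca-2,9-dienoate (open-chain aldol adduct) | CCOC(=O)/C=C/[C@H](O)CC(=O)[C@H](O)C/C=C(/Br)CC | intermediate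
15 | ethyl 2-[(2S,3R,6R)-6-[(2E)-3-bromopent-2-en-1-yl]-3-hydroxy-5-oxooxan-2-yl]acetate | CCOC(=O)C[C@@H]1O[C@H](C/C=C(/Br)CC)C(=O)C[C@H]1O | intermediate
16 | ethyl 2-[(2S,3R,6R)-6-[(2E)-3-bromopent-2-en-1-yl]-3-[(tert-butyldimethylsilyl)oxy]-5-oxooxan-2-yl]acetate | CCOC(=O)C[C@@H]1O[C@H](C/C=C(/Br)CC)C(=O)C[C@H]1O[Si](C)(C)C(C)(C)C | intermediate
17 | ethyl 2-[(2S,3R,5S,6R)-6-[(2E)-3-bromopent-2-en-1-yl]-3-[(tert-butyldimethylsilyl)oxy]-5-hydroxyoxan-2-yl]acetate | CCOC(=O)C[C@@H]1O[C@H](C/C=C(/Br)CC)[C@@H](O)C[C@H]1O[Si](C)(C)C(C)(C)C | intermediate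
18 | ethyl 2-[(2S,3R,5R,6R)-5-bromo-6-[(2E)-3-bromopent-2-en-1-yl]-3-[(tert-butyldimethylsilyl)oxy]oxan-2-yl]acetate | CCOC(=O)C[C@@H]1O[C@H](C/C=C(/Br)CC)[C@H](Br)C[C@H]1O[Si](C)(C)C(C)(C)C | intermediate
19 | 2-[(2S,3R,5R,6R)-5-bromo-6-[(2E)-3-bromopent-2-en-1-yl]-3-[(tert-butyldimethylsilyl)oxy]oxan-2-yl]acetaldehyde | O=CC[C@@H]1O[C@H](C/C=C(/Br)CC)[C@H](Br)C[C@H]1O[Si](C)(C)C(C)(C)C | intermediate
20 | tert-butyl({(2S,3R,5R,6R)-5-bromo-6-[(2E)-3-bromopent-2-en-1-yl]-2-[(2Z)-5-(triisopropylsilyl)pent-2-en-4-yn-1-yl]oxan-3-yl}oxy)dimethylsilane | CC(C)[Si](C#C/C=C\C[C@@H]1O[C@H](C/C=C(/Br)CC)[C@H](Br)C[C@H]1O[Si](C)(C)C(C)(C)C)(C(C)C)C(C)C | intermediate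
21 | (2S,3R,5R,6R)-5-bromo-6-[(2E)-3-bromopent-2-en-1-yl]-2-[(2Z)-pent-2-en-4-yn-1-yl]oxan-3-ol | C#C/C=C\C[C@@H]1O[C@H](C/C=C(/Br)CC)[C@H](Br)C[C@H]1O | intermediate
22 | (2S,3S,5R,6R)-5-bromo-6-[(2E)-3-bromopent-2-en-1-yl]-3-chloro-2-[(2Z)-pent-2-en-4-yn-1-yl]oxane, with the locants run the other way (2R,3R,5S,6S)-3-bromo-2-[(2E)-3-bromopent-2-en-1-yl]-5-chloro-6-[(2Z)-pent-2-en-4-yn-1-yl]oxane | C#C/C=C\C[C@@H]1O[C@H](C/C=C(/Br)CC)[C@H](Br)C[C@@H]1Cl | target

**Step count and risks**

Total step count: 17. Longest linear sequence: 16 steps (steps 1 to 4, then 6 to 17).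

Step 10 (bears the label "Proposed new method:") is the most likely to fail. Four processes could cause this:
- enolization toward C6–H, which would erode the C6 configuration or move the aldol to the wrong carbon;
- weak facial control in the aldol addition;
- retro-aldol or dehydration of the β-hydroxy ketone under the base;
- kinetic closure to the 2,6-trans ring.

The fallback uses known chemistry and separates the two bond formations. It sets out from 11. The titanium-mediated aldol reaction of this α-benzyloxy methyl ketone (TiCl4, i-Pr2NEt, CH2Cl2, −78 °C; then 13), a reaction class with established 1,4-anti selectivity, should give ethyl (2E,4R,7R,9E)-7-(benzyloxy)-10-bromo-4-hydroxy-6-oxododeca-2,9-dienoate F1. Debenzylation with BCl3 at −78 °C would then give 14 as an isolated compound, and DBU in CH2Cl2 would close it by oxa-Michael addition. The fallback comes back to the route at 15.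

Step 12 may suffer from poor facial selectivity of hydride delivery, since equatorial attack would give the axial C5 alcohol. The fallback sets out from 16 and makes a virtue of the opposite selectivity. LiB(s-Bu)3H in THF at −78 °C should attack equatorially and give ethyl 2-[(2S,3R,5R,6R)-6-[(2E)-3-bromopent-2-en-1-yl]-3-[(tert-butyldimethylsilyl)oxy]-5-hydroxyoxan-2-yl]acetate F2. Mitsunobu inversion (4-nitrobenzoic acid, PPh3, diisopropyl azodicarboxylate) would give ethyl 2-[(2S,3R,5S,6R)-6-[(2E)-3-bromopent-2-en-1-yl]-3-[(tert-butyldimethylsilyl)oxy]-5-[(4-nitrobenzoyl)oxy]oxan-2-yl]acetate F3. Ethanolysis with K2CO3 in EtOH comes back to the route at 17.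

Step 17 may fail through participation of the ring oxygen O1 in the departure of the activated C3 oxygen, which would lead to retention or ring contraction, or through elimination instead of substitution. The fallback sets out from 21 and replaces the oxyphosphonium pathway by a sulfonate displacement. Chloromethanesulfonyl chloride and pyridine would give (2S,3R,5R,6R)-5-bromo-6-[(2E)-3-bromopent-2-en-1-yl]-2-[(2Z)-pent-2-en-4-yn-1-yl]oxan-3-yl chloromethanesulfonate F4. LiCl in DMF would displace it with inversion, and the fallback comes back to the route at 22.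

Further compounds
F1 | step 10 | ethyl (2E,4R,7R,9E)-7-(benzyloxy)-10-bromo-4-hydroxy-6-oxododeca-2,9-dienoate | CCOC(=O)/C=C/[C@H](O)CC(=O)[C@H](OCc1ccccc1)C/C=C(/Br)CC
F2 | step 12 | ethyl 2-[(2S,3R,5R,6R)-6-[(2E)-3-bromopent-2-en-1-yl]-3-[(tert-butyldimethylsilyl)oxy]-5-hydroxyoxan-2-yl]acetate | CCOC(=O)C[C@@H]1O[C@H](C/C=C(/Br)CC)[C@H](O)C[C@H]1O[Si](C)(C)C(C)(C)C
F3 | step 12 | ethyl 2-[(2S,3R,5S,6R)-6-[(2E)-3-bromopent-2-en-1-yl]-3-[(tert-butyldimethylsilyl)oxy]-5-[(4-nitrobenzoyl)oxy]oxan-2-yl]acetate | CCOC(=O)C[C@@H]1O[C@H](C/C=C(/Br)CC)[C@@H](OC(=O)c2ccc(cc2)[N+](=O)[O-])C[C@H]1O[Si](C)(C)C(C)(C)C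
F4 | step 17 | (2S,3R,5R,6R)-5-bromo-6-[(2E)-3-bromopent-2-en-1-yl]-2-[(2Z)-pent-2-en-4-yn-1-yl]oxan-3-yl chloromethanesulfonate | C#C/C=C\C[C@@H]1O[C@H](C/C=C(/Br)CC)[C@H](Br)C[C@H]1OS(=O)(=O)CCl
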